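The ratio I carried through this flask was the leak ratio S: the rate at which target forms over the rate at which starting material is lost. Free catalyst stands once in each of these two rates and cancels, which leaves S = σ × coupling partner concentration × intermediate / starting material, with σ the leak constant, a kind of selectivity factor.

- south-west: starting material 0.40 M; coupling partner 1.05 equiv (fed, over 2.5 h); free catalyst 2.1 mol%; run made earlier; the fed solution adds 1.0 times the starting volume
- flask: starting material 0.20 M; coupling partner 1.05 equiv (fed, over 2.5 h); free catalyst 2.1 mol%; time 4.0 h; the fed solution adds 1.0 times the starting volume

- south-west (time / min: intermediate / %, target / %): 3.00: 3.5, 0; 10.0: 10.3, 0.1; 15.0: 14.6, 0; 25.0: 23.0, 0.6; 40.0: 32.7, 1.0; 50.0: 36.8, 2.0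

(scatter of a reading: 0.3 percentage points)

- amount of intermediate in percent of the starting material charged, at 25 min, 80 min and 4.0 h

- amounts are per litre of the starting volume; all of the dose is in the solution fed
- the numbers in the tables scatter with a standard deviation of 0.3 percentage points
- reactions considered so far: coupling partner + free catalyst -> spent catalyst; starting material + free catalyst -> free catalyst + intermediate; coupling partner + free catalyst + intermediate -> free catalyst + target
- no earlier run changes the charge of free catalyst; that part of a forecast is a guess

I kept the books on starting material, the limiting reagent. Between 25.0 min and 50.0 min of the south-west run, target gained 1.4 percentage points while starting material lost 15 points, so S read 0.0921, a reading that rests on a small difference. At the midpoint, 37.5 min, the dosed coupling partner stood near 0.0840 M and intermediate over starting material near 0.435. That gave the leak constant σ = 2.52 L mol⁻¹.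

My first entry was starting material left. Counting minutes as worth less while the feed dilutes the catalyst, the south-west run gave a first-order constant of 0.0114 min⁻¹. I scaled it to the flask's lower concentration, booked no catalyst loss, and counted 149 min of such minutes up to 4.0 h, which left 42.8 % of the starting material. The second entry was target. With the coupling partner taken as fully present, S ended near 0.353. It starts at zero and climbs steeply, so I used a third of that value as its mean over the conversion, which booked 6.73 %. The remainder, 50.4 %, was intermediate, and the books closed.

The forecast said 12.4 %, 30.2 % and 51 %, on the ground that “the first step runs at half the rate and the second at a quarter”; its last value stood higher than my 50.4 %.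

The flask gave 12.3 %, 29.8 % and 50.5 %.

    coupling partner + free catalyst → spent catalyst (k = 0.648 L mol⁻¹ h⁻¹)
    starting material + free catalyst → free catalyst + intermediate (k = 81.7 L mol⁻¹ h⁻¹)
    coupling partner + free catalyst + intermediate → free catalyst + target (k = 179 L² mol⁻² h⁻¹)

At 4.00 h the flask held target 4.40 % against my 6.73 %, and starting material 45.1 % against my 42.8 %. Put to those simulated amounts, σ gives S = 0.283, less than one, so by this reading intermediate was still gaining. At 40.0 h the same flask held intermediate 64.6 %, starting material 5.31 % and coupling partner 69.6 %, and there σ puts target forming faster than starting material is lost, with S = 2.24.

The data come from a simulation for substances that don't exist, noise included.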